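Start from the midnight run: at its first reading, 5.00 min, X and L together already fall short of the charge by 0.275 M, and that flask got 0.28 M of Q. The autumn run reads 0.0901 M short against 0.085 M of Q. So count one L lost per Q, early.

all flasks: L 0.91 M; Z 3.6 mM
- autumn: Q 0.085 M; run made earlier
- spring: Q 0.16 M; run made earlier
- midnight: Q 0.28 M; run made earlier
- south-east: Q 0.0910 M; time 1.0 h
- east: Q 0.250 M; time 1.0 h

- autumn (time / min: X / %, L / %): 5.00: 29.4, 60.7; 15.0: 52.0, 39.1; 30.0: 56.4, 34.0; 40.0: 57.3, 33.8; 60.0: 57.3, 34.0
- spring (time / min: X / %, L / %): 5.00: 25.6, 56.7; 10.0: 37.3, 44.1; 15.0: 44.1, 38.6; 30.0: 47.9, 34.0; 60.0: 48.4, 33.6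
- midnight (time / min: X / %, L / %): 5.00: 19.2, 50.6; 15.0: 31.7, 37.4; 30.0: 36.0, 34.4; 40.0: 35.4, 34.0; 60.0: 35.6, 34.3

(scatter of a reading: 0.5 percentage points)

- the average divides the monomer in chains by the number of chains begun, living and dead together
- the earlier runs do not show the number of chains; that part of a forecast is a guess

1. which of the two ends with the longer chains by the average number of monomer units in a chain (chains begun, living or dead) ("neither" if they lie within 10%) (south-east / east / neither)
2. average number of monomer units in a chain (chains begun, living or dead) at the end, south-east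
3. average number of monomer units in a chain (chains begun, living or dead) at the end, east

Reckon with what is left, not with what is made. At 60.0 min the L reads 34.0%, 33.6% and 34.3% in the earlier runs, with Q ranging from 0.085 M to 0.28 M. Take the mean as the fraction left, f = 34.0%, the equilibrium monomer level.

Does a new flask reach it? In the autumn run X stands 28 percentage points below its last reading at 5.00 min and 5.3 points below at 15.0 min. Read from those two points, that gap shrinks at 0.166 min⁻¹, and if a new flask keeps that pace, my estimate for 1.0 h is a fraction 0.00473% of it left. I take both new flasks as stopped.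

c(L) left = 0.91 M × 34.0% = 0.309 M

south-east: c(X) = 0.91 M − 0.309 M − 0.0910 M = 0.510 M

east: c(X) = 0.91 M − 0.309 M − 0.250 M = 0.351 M

Call this the stock: the L charged, less the L left at the stop, less the L lost to Q. Length is stock over chains. One chain per Z gives 142 for south-east and 97.5 for east.

That count is the weak link, since the readings do not show it. So lean on the ratio instead. If both flasks hold the same count, it cancels, leaving 1.45. That is outside the margin of 10%, so my estimate is that south-east ends longer than east, while the level stays a guess.

The forecast gives south-east, with 142 and 97: “I assume one chain per Z”.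

The flask gives south-east, with 455 against 320 in east.

    Q + L → D (k = 0.100 M⁻¹ s⁻¹)
    L + Z → G + X (k = 0.140 M⁻¹ s⁻¹)
    2 Z → E (k = 110 M⁻¹ s⁻¹)
    L + G → X + G, rate k4*[G]*[L] (k = 2.20 M⁻¹ s⁻¹)
    X + G → L + G, rate k5*[G] as long as [X] is above zero (k = 0.670 s⁻¹)

The south-east stock over its length gives 1.12 mM of chains. At 1.00 h that flask holds G at 0.00113 M beside E at 0.00123 M, each E made from two Z. The charge of Z is 3.21 times that count.

Now the neighbour of south-east charged with 0.36 M of Q: its stock is 0.241 M, and over 1.12 mM of chains that makes 215. The computed flask gives 224.

The runs are simulated for substances that don't exist; scatter was added.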